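I counted the catalyst that works.

- red: substrate 20 mM; reagent 50 mM; free catalyst 11 µM; impurity 2.6 µM; the very flask that is asked about, followed so far
- flask: substrate 20 mM; reagent 50.0 mM; free catalyst 11 µM; impurity 2.6 µM

red run (percent of the substrate charged)

| time / min | target / % | substrate / % |
|---|---|---|
| 6.00 | 2.3 | 97.8 |
| 8.00 | 2.6 | 97.5 |
| 12.0 | 4.8 | 96.5 |
| 20.0 | 5.7 | 94.6 |
| 30.0 | 7.9 | 91.0 |
| 50.0 | 13.3 | 87.6 |
| 80.0 | 19.9 | 80.8 |

(each reading ± 0.5 percentage points)

- no earlier run changes the charge of free catalyst; that part of a forecast is a guess

- apparent order in free catalyst when 20% of the substrate are converted (percent change of the rate of making target for one percent more free catalyst charged)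
- factor on the rate of making target when 20% of the substrate are converted if free catalyst is charged twice over

The red run is this same flask, and no run changed the catalyst charge, so what follows is my own reckoning by hand. The target readings in the red run bent. I divided the slope from 30.0 min to 80.0 min by the slope up to 12.0 min, so that time dropped out, and read 0.600, a rough figure under that scatter. I took the bend as catalyst lost to impurity, one for one:

working share = (free catalyst charged − impurity charged) / free catalyst charged = 0.764

This part of the charge that the impurity leaves over, the working share, stood higher than the bend I had read, and I kept it because it came from the charges.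

I turned the free catalyst first. If the rate follows the working catalyst, then:

order in free catalyst = 1 / working share = 1.31

factor on doubling = (1 + working share) / working share = 2.31

I turned the impurity next, by hand. On the same assumption, I reckoned the percent taken off the rate by one percent more of it:

(1 − working share) / working share = 0.309

The forecast gave 1.3 and 2.3, on the grounds “My guess is that the impurity binds catalyst stoichiometrically”.

The flask gave an order of 1.5 and a factor of 2.46, each higher than the forecast but within its margin.

    reagent + free catalyst → catalyst intermediate A (k = 13200 L mol⁻¹ h⁻¹)
    catalyst intermediate C → free catalyst + target (k = 1420 h⁻¹)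
    free catalyst + impurity → spent catalyst (k = 9.34 × 10⁵ L mol⁻¹ h⁻¹)
    catalyst intermediate A → by-product + catalyst intermediate B (k = 11200 h⁻¹)
    substrate + catalyst intermediate B ⇌ catalyst intermediate C (K = 120 L mol⁻¹, k = 5.74 × 10⁵ L mol⁻¹ h⁻¹)
    2 reagent → self-condensation product (k = 1.57 L mol⁻¹ h⁻¹)

At 1.50 h the flask still held 0.0726% of its impurity, and 23.6% of its catalyst stood as spent catalyst, the off-cycle form. I reckoned the working share of 0.764 for a flask whose impurity has been consumed, so I held it against that moment: free catalyst and catalyst intermediates A, B and C together came to 76.4% of the catalyst charged.

The readings are simulated with constants of no real substance; scatter was added.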